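## Retrosynthetic overview

1. The target is (2S)-naringenin with a (2R)-1-methylpiperidin-2-yl group at C6. The last operations only unmask O5, O7 and O4' (two TIPS ethers, one benzyl ether) and turn N-Cbz into N-CH3.
2. Key disconnection: C2–C3 of ring C. C2–H is both α to the ring oxygen O1 and benzylic to ring B, and it lies 1,6 to C3 across the rigid C4–C4a–C8a–O1 unit of ring A. C2 and ring B can therefore enter as an ordinary 4-(benzyloxy)benzyl ether on O1, and C3 as a diazoacetyl carbenoid that inserts stereoselectively into that C–H bond.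
3. Diazoacetyl ⇐ acetyl ⇐ iodide on ring A. While the piperidine carbon is flanked by two identical OTIPS groups, the two free ring positions are equivalent, so the acyl group must land between O5 and the benzylated oxygen. This fixes 6- and not 8-substitution.
4. Piperidine ⇐ Ellman addition of 4-chlorobutylmagnesium bromide to the (S)-sulfinimine of a symmetric 2,4,6-trioxygenated benzaldehyde, then N-alkylative ring closure.
5. Order of ring formation: rings A and B are bought; the piperidine ring is closed in step 5; the pyranone ring C is closed in step 10.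

Key step: step 10

Remark on numbering: flavanone numbering (O1, C2, C3, C4, C4a, C5–C8, C8a; piperidine carbon C2') is used for all intermediates.

Assumption: the sense of induction of Rh2(PTTL)4 in step 10 is not secure for this substrate; a model insertion would show which catalyst enantiomer furnishes the drawn configuration, and that is the one used.

## Route

Step 1
Reactants: 1 2,4,6-trihydroxybenzaldehyde; 2 4-(benzyloxy)benzyl chloride
Product: 3 4-{[4-(benzyloxy)benzyl]oxy}-2,6-dihydroxybenzaldehyde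
Conditions: K2CO3 (1.0 equiv), DMF, 0 °C → rt
Reagents that add atoms: none
Why: Williamson ether synthesis: the 4-OH, para to the formyl group, is the most acidic hydroxyl and the only one not locked in a hydrogen bond to C=O, so one equivalent of base and electrophile should alkylate it selectively.

Step 2
Reactants: 3 4-{[4-(benzyloxy)benzyl]oxy}-2,6-dihydroxybenzaldehyde
Product: 4 4-{[4-(benzyloxy)benzyl]oxy}-2,6-bis(triisopropylsilyloxy)benzaldehyde
Conditions: TIPSOTf (2.4 equiv), 2,6-lutidine, CH2Cl2, 0 °C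
Reagents that add atoms: triisopropylsilyl trifluoromethanesulfonate, CC(C)[Si](OS(=O)(=O)C(F)(F)F)(C(C)C)C(C)C
Why: O-silylation of phenols with a silyl triflate, strong enough for the two hydrogen-bonded ortho hydroxyls; TIPS is chosen because it carries no C–H next to oxygen for the later carbenoid, resists base and migration, and keeps ring A symmetric.

Step 3
Reactants: 4 4-{[4-(benzyloxy)benzyl]oxy}-2,6-bis(triisopropylsilyloxy)benzaldehyde; 5 (S)-2-methylpropane-2-sulfinamide
Product: 6 (S,E)-N-{4-[(4-benzyloxybenzyl)oxy]-2,6-bis(triisopropylsilyloxy)benzylidene}-2-methylpropane-2-sulfinamide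
Conditions: Ti(OEt)4 (2 equiv), THF, 60 °C
Reagents that add atoms: none
Why: Ellman condensation of an aldehyde with tert-butanesulfinamide, Ti(OEt)4 serving as Lewis acid and water scavenger, should give the E-configured N-sulfinyl aldimine without touching the silyl or benzyl ethers.

Step 4
Reactants: 6 (S,E)-N-sulfinyl aldimine; 7 1-bromo-4-chlorobutane
Product: 9 (S)-N-[(1R)-1-{4-[(4-benzyloxybenzyl)oxy]-2,6-bis(triisopropylsilyloxy)phenyl}-5-chloropentyl]-2-methylpropane-2-sulfinamide, via 4-chlorobutylmagnesium bromide 8 (not isolated)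
Conditions: 7, Mg, Et2O, rt; then 6, CH2Cl2, −48 °C → rt; aq. NH4Cl
Reagents that add atoms: none
Why: Ellman 1,2-addition of a Grignard reagent to an N-sulfinyl aldimine in a non-coordinating solvent: the six-membered chair transition state with magnesium bound to the sulfinyl oxygen and the tert-butyl group equatorial delivers the alkyl group to one face, which for the (S)-sulfinyl aryl aldimine should give the (R)-configured carbinamine carbon (the future C2'), the weakly coordinating OTIPS groups not competing for magnesium.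

Step 5
Reactants: 9 (S)-N-[(1R)-1-aryl-5-chloropentyl]sulfinamide
Product: 11 (2R)-2-{4-[(4-benzyloxybenzyl)oxy]-2,6-bis(triisopropylsilyloxy)phenyl}piperidine, via amine hydrochloride 10 (not isolated)
Conditions: HCl (4 M in dioxane, 3 equiv), MeOH, 0 °C; then iPr2NEt, NaI (cat.), MeCN, 60 °C
Reagents that add atoms: none
Why: Acidic cleavage of the N-sulfinyl group followed by intramolecular SN2 N-alkylation (6-exo-tet) of the primary amine by the primary chloride should close the piperidine ring without involving the stereocenter.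

Step 6
Reactants: 11 (2R)-2-arylpiperidine
Product: 12 benzyl (2R)-2-{4-[(4-benzyloxybenzyl)oxy]-2,6-bis(triisopropylsilyloxy)phenyl}piperidine-1-carboxylate
Conditions: CbzCl, NaHCO3, CH2Cl2/H2O, 0 °C → rt
Reagents that add atoms: benzyl chloroformate, O=C(Cl)OCc1ccccc1
Why: Schotten–Baumann carbamate formation makes the nitrogen non-basic and non-nucleophilic for the iodination, the palladium step and the rhodium carbenoid, and the Cbz group can later be turned into N-methyl in one operation.

Step 7
Reactants: 12 N-Cbz arylpiperidine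
Product: 13 benzyl (2R)-2-{4-[(4-benzyloxybenzyl)oxy]-3-iodo-2,6-bis(triisopropylsilyloxy)phenyl}piperidine-1-carboxylate
Conditions: NIS (1.05 equiv), MeCN, 0 °C, dark
Reagents that add atoms: N-iodosuccinimide, O=C1CCC(=O)N1I
Why: Electrophilic aromatic iodination of a phloroglucinol-type triether: the two free positions of ring A are equivalent (they exchange by rotation about the aryl–C2' bond), so only one constitutional isomer can form, with iodine between an OTIPS group and the benzylic ether oxygen, while the less electron-rich benzyl ether and Cbz rings should not react.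

Step 8
Reactants: 13 aryl iodide
Product: 15 benzyl (2R)-2-{3-acetyl-4-[(4-benzyloxybenzyl)oxy]-2,6-bis(triisopropylsilyloxy)phenyl}piperidine-1-carboxylate, via enol ether 14 (not isolated)
Conditions: tributyl(1-ethoxyvinyl)stannane, PdCl2(PPh3)2 (5 mol%), toluene, 100 °C; then 1 M HCl, THF, rt
Reagents that add atoms: tributyl(1-ethoxyvinyl)stannane, C=C(OCC)[Sn](CCCC)(CCCC)CCCC; water, O
Why: Stille coupling with an acetyl-anion equivalent followed by enol ether hydrolysis installs the acetyl group at the iodinated carbon under neutral and then mildly acidic conditions, avoiding both Friedel–Crafts acid (benzylic ether cleavage) and an aryllithium next to OTIPS (silyl migration).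

Step 9
Reactants: 15 methyl ketone
Product: 18 benzyl (2R)-2-{4-[(4-benzyloxybenzyl)oxy]-3-(2-diazoacetyl)-2,6-bis(triisopropylsilyloxy)phenyl}piperidine-1-carboxylate, via lithium enolate 16 (not isolated), via trifluoroacetyl diketone 17 (not isolated)
Conditions: LiHMDS (1.1 equiv), THF, −78 °C; CF3CO2CH2CF3; 5% aq. HCl quench; then MsN3, Et3N, H2O, MeCN, rt
Reagents that add atoms: methanesulfonyl azide, CS(=O)(=O)N=[N+]=[N-] (the two diazo nitrogens); 2,2,2-trifluoroethyl trifluoroacetate, O=C(OCC(F)(F)F)C(F)(F)F (trifluoroacetyl group of 17 only, lost again before 18)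
Why: Detrifluoroacetylative diazo transfer (Regitz type): kinetic enolisation of the methyl ketone, C-trifluoroacetylation to activate the methyl group, and diazo transfer from the sulfonyl azide with loss of the trifluoroacetyl group should give the terminal diazoketone, the carbamate, TIPS ethers and benzyl ethers being inert.

Step 10
Reactants: 18 diazoketone
Product: 19 benzyl (2R)-2-[(2S)-2-(4-benzyloxyphenyl)-4-oxo-5,7-bis(triisopropylsilyloxy)chroman-6-yl]piperidine-1-carboxylate
Conditions: Rh2(PTTL)4 (2 mol%) of the handedness that delivers the (2S)-flavanone, CH2Cl2, 0 °C, slow addition of 18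
Reagents that add atoms: none
Why: Rh2(PTTL)4 extrudes N2 from 18 to give an electrophilic dirhodium carbenoid at the future C3, which inserts into one C–H bond of the O–CH2 group on the oxygen ortho to the carbonyl through a three-centre, hydride-transfer-like transition state, the developing positive charge at the future C2 being stabilised by the O1 lone pair and by the 4-benzyloxyphenyl ring. The closest known reaction type is the dirhodium-tetracarboxylate-catalysed intramolecular C–H insertion of 2-alkoxyaryl diazoketones to chroman-4-ones, together with enantioselective insertions into benzylic ether C–H bonds with phthalimido-amino-acid dirhodium catalysts. Ring C is closed by a 1,6 C–H insertion: the planar C4–C4a–C8a–O1 unit holds the carbenoid carbon and the benzylic carbon in a 1,6 relationship, so a six-membered ring is the only insertion product within reach. The C2 stereocenter is set by the catalyst, whose chiral carboxylate pocket must distinguish the two diastereotopic benzylic hydrogens; the remote C2' center should exert no useful bias, and a C2 epimer is a diastereomer that chromatography can remove. The step needs chemoselectivity for C–H insertion over oxonium-ylide formation with 1,2-benzyl shift and over reaction at the other ortho oxygen; this is secured by the low basicity of the vinylogous-ester oxygen O1, by the TIPS group on O5 (no C–H α to oxygen, shielded oxygen), by the non-basic carbamate nitrogen, and by a carboxylate catalyst, which favours insertion over ylide chemistry.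

Step 11
Reactants: 19 protected flavanone
Product: 21 (2S)-2-(4-hydroxyphenyl)-6-[(2R)-1-methylpiperidin-2-yl]-5,7-bis(triisopropylsilyloxy)chroman-4-one, via secondary amine 20 (not isolated)
Conditions: H2 (1 atm), 10% Pd/C, aq. HCHO, MeOH/EtOAc, rt
Reagents that add atoms: formaldehyde, C=O
Why: Hydrogenolysis of the benzyl carbamate and of the benzyl ether on ring B, with in situ reductive amination of the liberated secondary amine by formaldehyde, should give the N-methyl group under neutral conditions that do not epimerise C2 or C2', the TIPS ethers keeping ring A unreactive toward formaldehyde.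

Step 12
Reactants: 21 bis-TIPS ether
Product: 22 (2S)-5,7-dihydroxy-2-(4-hydroxyphenyl)-6-[(2R)-1-methylpiperidin-2-yl]chroman-4-one (target)
Conditions: HF·pyridine, pyridine/THF, 0 °C → rt; pH 7 buffer work-up, no heating
Reagents that add atoms: none
Why: Fluoride-mediated cleavage of the two aryl silyl ethers under buffered, weakly acidic conditions should release the 5- and 7-hydroxyls while avoiding the base that would open ring C by retro-oxa-Michael reaction (loss of C2 configuration) or trigger retro-Mannich ionisation at C2'.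

## Compound list

1 | 2,4,6-trihydroxybenzaldehyde | O=Cc1c(O)cc(O)cc1O | starting material
2 | 4-(benzyloxy)benzyl chloride | ClCc1ccc(OCc2ccccc2)cc1 | starting material
3 | 4-{[4-(benzyloxy)benzyl]oxy}-2,6-dihydroxybenzaldehyde | O=Cc1c(O)cc(OCc2ccc(OCc3ccccc3)cc2)cc1O | intermediate
4 | 4-{[4-(benzyloxy)benzyl]oxy}-2,6-bis(triisopropylsilyloxy)benzaldehyde | O=Cc1c(O[Si](C(C)C)(C(C)C)C(C)C)cc(OCc2ccc(OCc3ccccc3)cc2)cc1O[Si](C(C)C)(C(C)C)C(C)C | intermediate
5 | (S)-2-methylpropane-2-sulfinamide | CC(C)(C)[S@@](N)=O | starting material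
6 | (S,E)-N-{4-[(4-benzyloxybenzyl)oxy]-2,6-bis(triisopropylsilyloxy)benzylidene}-2-methylpropane-2-sulfinamide | CC(C)(C)[S@@](/N=C/c1c(O[Si](C(C)C)(C(C)C)C(C)C)cc(OCc2ccc(OCc3ccccc3)cc2)cc1O[Si](C(C)C)(C(C)C)C(C)C)=O | intermediate
7 | 1-bromo-4-chlorobutane | ClCCCCBr | starting material
8 | 4-chlorobutylmagnesium bromide | ClCCCC[Mg]Br | intermediate
9 | (S)-N-[(1R)-1-{4-[(4-benzyloxybenzyl)oxy]-2,6-bis(triisopropylsilyloxy)phenyl}-5-chloropentyl]-2-methylpropane-2-sulfinamide | CC(C)(C)[S@@](N[C@H](CCCCCl)c1c(O[Si](C(C)C)(C(C)C)C(C)C)cc(OCc2ccc(OCc3ccccc3)cc2)cc1O[Si](C(C)C)(C(C)C)C(C)C)=O | intermediate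
10 | (1R)-1-{4-[(4-benzyloxybenzyl)oxy]-2,6-bis(triisopropylsilyloxy)phenyl}-5-chloropentan-1-amine hydrochloride | Cl.N[C@H](CCCCCl)c1c(O[Si](C(C)C)(C(C)C)C(C)C)cc(OCc2ccc(OCc3ccccc3)cc2)cc1O[Si](C(C)C)(C(C)C)C(C)C | intermediate
11 | (2R)-2-{4-[(4-benzyloxybenzyl)oxy]-2,6-bis(triisopropylsilyloxy)phenyl}piperidine | N1CCCC[C@@H]1c1c(O[Si](C(C)C)(C(C)C)C(C)C)cc(OCc2ccc(OCc3ccccc3)cc2)cc1O[Si](C(C)C)(C(C)C)C(C)C | intermediate
12 | benzyl (2R)-2-{4-[(4-benzyloxybenzyl)oxy]-2,6-bis(triisopropylsilyloxy)phenyl}piperidine-1-carboxylate | O=C(OCc1ccccc1)N1CCCC[C@@H]1c1c(O[Si](C(C)C)(C(C)C)C(C)C)cc(OCc2ccc(OCc3ccccc3)cc2)cc1O[Si](C(C)C)(C(C)C)C(C)C | intermediate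
13 | benzyl (2R)-2-{4-[(4-benzyloxybenzyl)oxy]-3-iodo-2,6-bis(triisopropylsilyloxy)phenyl}piperidine-1-carboxylate | O=C(OCc1ccccc1)N1CCCC[C@@H]1c1c(O[Si](C(C)C)(C(C)C)C(C)C)c(I)c(OCc2ccc(OCc3ccccc3)cc2)cc1O[Si](C(C)C)(C(C)C)C(C)C | intermediate
14 | benzyl (2R)-2-{4-[(4-benzyloxybenzyl)oxy]-3-(1-ethoxyvinyl)-2,6-bis(triisopropylsilyloxy)phenyl}piperidine-1-carboxylate | O=C(OCc1ccccc1)N1CCCC[C@@H]1c1c(O[Si](C(C)C)(C(C)C)C(C)C)c(C(=C)OCC)c(OCc2ccc(OCc3ccccc3)cc2)cc1O[Si](C(C)C)(C(C)C)C(C)C | intermediate
15 | benzyl (2R)-2-{3-acetyl-4-[(4-benzyloxybenzyl)oxy]-2,6-bis(triisopropylsilyloxy)phenyl}piperidine-1-carboxylate | O=C(OCc1ccccc1)N1CCCC[C@@H]1c1c(O[Si](C(C)C)(C(C)C)C(C)C)c(C(C)=O)c(OCc2ccc(OCc3ccccc3)cc2)cc1O[Si](C(C)C)(C(C)C)C(C)C | intermediate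
16 | lithium enolate of 15 | O=C(OCc1ccccc1)N1CCCC[C@@H]1c1c(O[Si](C(C)C)(C(C)C)C(C)C)c(C(=C)O[Li])c(OCc2ccc(OCc3ccccc3)cc2)cc1O[Si](C(C)C)(C(C)C)C(C)C | intermediate
17 | benzyl (2R)-2-{4-[(4-benzyloxybenzyl)oxy]-3-(4,4,4-trifluoro-3-oxobutanoyl)-2,6-bis(triisopropylsilyloxy)phenyl}piperidine-1-carboxylate | O=C(OCc1ccccc1)N1CCCC[C@@H]1c1c(O[Si](C(C)C)(C(C)C)C(C)C)c(C(=O)CC(=O)C(F)(F)F)c(OCc2ccc(OCc3ccccc3)cc2)cc1O[Si](C(C)C)(C(C)C)C(C)C | intermediate
18 | benzyl (2R)-2-{4-[(4-benzyloxybenzyl)oxy]-3-(2-diazoacetyl)-2,6-bis(triisopropylsilyloxy)phenyl}piperidine-1-carboxylate | O=C(OCc1ccccc1)N1CCCC[C@@H]1c1c(O[Si](C(C)C)(C(C)C)C(C)C)c(C(=O)C=[N+]=[N-])c(OCc2ccc(OCc3ccccc3)cc2)cc1O[Si](C(C)C)(C(C)C)C(C)C | intermediate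
19 | benzyl (2R)-2-[(2S)-2-(4-benzyloxyphenyl)-4-oxo-5,7-bis(triisopropylsilyloxy)chroman-6-yl]piperidine-1-carboxylate | O=C(OCc1ccccc1)N1CCCC[C@@H]1c1c(O[Si](C(C)C)(C(C)C)C(C)C)cc2c(c1O[Si](C(C)C)(C(C)C)C(C)C)C(=O)C[C@@H](c1ccc(OCc3ccccc3)cc1)O2 | intermediate
20 | (2S)-2-(4-hydroxyphenyl)-6-[(2R)-piperidin-2-yl]-5,7-bis(triisopropylsilyloxy)chroman-4-one | N1CCCC[C@@H]1c1c(O[Si](C(C)C)(C(C)C)C(C)C)cc2c(c1O[Si](C(C)C)(C(C)C)C(C)C)C(=O)C[C@@H](c1ccc(O)cc1)O2 | intermediate
21 | (2S)-2-(4-hydroxyphenyl)-6-[(2R)-1-methylpiperidin-2-yl]-5,7-bis(triisopropylsilyloxy)chroman-4-one | CN1CCCC[C@@H]1c1c(O[Si](C(C)C)(C(C)C)C(C)C)cc2c(c1O[Si](C(C)C)(C(C)C)C(C)C)C(=O)C[C@@H](c1ccc(O)cc1)O2 | intermediate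
22 | (2S)-5,7-dihydroxy-2-(4-hydroxyphenyl)-6-[(2R)-1-methylpiperidin-2-yl]chroman-4-one | CN1CCCC[C@@H]1c1c(O)cc2c(c1O)C(=O)C[C@@H](c1ccc(O)cc1)O2 | target

## Step count and risks

Total step count: 12. Longest linear sequence: 12 steps (1 → 22).

Steps most likely to fail:

**Step 10 (key step).** The carbenoid may be diverted into oxonium-ylide formation at O1 followed by a 1,2-benzyl shift, or the catalyst may discriminate the two benzylic hydrogens poorly. The fallback sets out from 15 and comes back at 19; it gives up carbenoid chemistry and sets C2 by a catalytic asymmetric conjugate arylation.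
- Oxidative cleavage of the electron-rich benzylic ether of 15 (DDQ, CH2Cl2/H2O) should give the 2'-hydroxyacetophenone F1.
- Condensation with N,N-dimethylformamide dimethyl acetal (toluene, 90 °C) should give the enaminone F2.
- Mild acid (TsOH, CH2Cl2) should close it to the chromone F3.
- Conjugate addition of 4-(benzyloxy)phenylboronic acid under Pd(OCOCF3)2 and t-BuPyOX (NH4PF6, H2O, ClCH2CH2Cl, 60 °C), with the ligand antipode that delivers the (2S) series, should give 19.

**Step 4.** Facial selectivity may be poor, or addition sluggish, at the di-ortho-substituted and very electron-rich aldimine. The fallback sets out from 4 and comes back at 11; it sets C2' by catalytic asymmetric reduction instead of auxiliary control.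
- Addition of 8 to aldehyde 4 should give the racemic carbinol F4.
- Dess–Martin oxidation should give the aryl ketone F5.
- NaN3 in DMF should give the azido ketone F6.
- PPh3 in THF (Staudinger reduction and intramolecular aza-Wittig reaction) should close the cyclic imine F7.
- Asymmetric hydrogenation ([Ir(cod)Cl]2, chiral bisphosphine of the f-Binaphane type, I2, H2), with the ligand antipode chosen for (R), should give 11.

**Step 9.** A TIPS group may migrate from O5 to the enolate oxygen, or trifluoroacetylation of the crowded methyl ketone may stay incomplete. The fallback sets out from 13 and comes back at 18; it makes the diazo group without any strong-base enolate.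
- The Stille coupling of step 8 is run to the enol ether 14, which is not hydrolysed but treated with NBS in THF/H2O at −20 °C to give the bromomethyl ketone F8.
- N,N'-Ditosylhydrazine and DBU (THF, 0 °C) should convert F8 into 18 by N-alkylation and twofold sulfinate elimination.

Further compounds

F1 | step 10 | benzyl (2R)-2-[3-acetyl-4-hydroxy-2,6-bis(triisopropylsilyloxy)phenyl]piperidine-1-carboxylate | O=C(OCc1ccccc1)N1CCCC[C@@H]1c1c(O[Si](C(C)C)(C(C)C)C(C)C)c(C(C)=O)c(O)cc1O[Si](C(C)C)(C(C)C)C(C)C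
F2 | step 10 | benzyl (2R)-2-{3-[(E)-3-(dimethylamino)acryloyl]-4-hydroxy-2,6-bis(triisopropylsilyloxy)phenyl}piperidine-1-carboxylate | O=C(OCc1ccccc1)N1CCCC[C@@H]1c1c(O[Si](C(C)C)(C(C)C)C(C)C)c(C(=O)/C=C/N(C)C)c(O)cc1O[Si](C(C)C)(C(C)C)C(C)C
F3 | step 10 | benzyl (2R)-2-[4-oxo-5,7-bis(triisopropylsilyloxy)-4H-chromen-6-yl]piperidine-1-carboxylate | O=C(OCc1ccccc1)N1CCCC[C@@H]1c1c(O[Si](C(C)C)(C(C)C)C(C)C)cc2occc(=O)c2c1O[Si](C(C)C)(C(C)C)C(C)C
F4 | step 4 | rac-1-{4-[(4-benzyloxybenzyl)oxy]-2,6-bis(triisopropylsilyloxy)phenyl}-5-chloropentan-1-ol | OC(CCCCCl)c1c(O[Si](C(C)C)(C(C)C)C(C)C)cc(OCc2ccc(OCc3ccccc3)cc2)cc1O[Si](C(C)C)(C(C)C)C(C)C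
F5 | step 4 | 1-{4-[(4-benzyloxybenzyl)oxy]-2,6-bis(triisopropylsilyloxy)phenyl}-5-chloropentan-1-one | O=C(CCCCCl)c1c(O[Si](C(C)C)(C(C)C)C(C)C)cc(OCc2ccc(OCc3ccccc3)cc2)cc1O[Si](C(C)C)(C(C)C)C(C)C
F6 | step 4 | 5-azido-1-{4-[(4-benzyloxybenzyl)oxy]-2,6-bis(triisopropylsilyloxy)phenyl}pentan-1-one | O=C(CCCCN=[N+]=[N-])c1c(O[Si](C(C)C)(C(C)C)C(C)C)cc(OCc2ccc(OCc3ccccc3)cc2)cc1O[Si](C(C)C)(C(C)C)C(C)C
F7 | step 4 | 6-{4-[(4-benzyloxybenzyl)oxy]-2,6-bis(triisopropylsilyloxy)phenyl}-2,3,4,5-tetrahydropyridine | C1CCC(=NC1)c1c(O[Si](C(C)C)(C(C)C)C(C)C)cc(OCc2ccc(OCc3ccccc3)cc2)cc1O[Si](C(C)C)(C(C)C)C(C)C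
F8 | step 9 | benzyl (2R)-2-{4-[(4-benzyloxybenzyl)oxy]-3-(2-bromoacetyl)-2,6-bis(triisopropylsilyloxy)phenyl}piperidine-1-carboxylate | O=C(OCc1ccccc1)N1CCCC[C@@H]1c1c(O[Si](C(C)C)(C(C)C)C(C)C)c(C(=O)CBr)c(OCc2ccc(OCc3ccccc3)cc2)cc1O[Si](C(C)C)(C(C)C)C(C)C
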